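In a one-step world, solid substrate and activator become ring directly, and heat simply speeds that step. The earlier runs do not read that way.

common to all: activator 1.56 M (fed, over 1.0 min)

| charge | solid substrate | temperature | remark | time |
|---|---|---|---|---|
| north-west | 0.39 M | 15 °C | run made earlier; the fed solution adds 0.50 times the starting volume |  |
| north-east | 1.6 M | 37 °C | run made earlier; the fed solution adds 0.50 times the starting volume |  |
| winter | 0.78 M |  | at 5 °C until 1.0 min, from then on at 45 °C; the fed solution adds 0.50 times the starting volume | 5.0 min |
| spring | 0.78 M |  | at 5 °C throughout; the fed solution adds 0.50 times the starting volume | 10 min |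

north-west run (percent of the solid substrate charged)

| time / min | ring / % | solid substrate / % |
|---|---|---|
| 0.250 | 0.1 | 95.3 |
| 0.667 | 2.8 | 83.9 |
| 1.33 | 14.1 | 63.7 |
| 3.00 | 59.3 | 9.1 |

north-east run (percent of the solid substrate charged)

| time / s | ring / % | solid substrate / % |
|---|---|---|
| 10.0 | 0 | 98.5 |
| 12.0 | 0 | 98.6 |
| 25.0 | 0.3 | 96.0 |
| 60.0 | 5.9 | 95.2 |

(standard deviation of a reading: 1 percentage point)

- amounts are per litre of the starting volume; all of the dose is in the solution fed
- solid substrate is a solid; its amount is given per volume of the solution
- the analysis behind the earlier runs scatters by 1 percentage point, standard deviation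
- at the start none of the solid substrate is in solution
- what has only dissolved of solid substrate counts as not reacted

1. the flask that ends with the higher amount of ring, in percent of the solid substrate charged, or "neither" when 2 percentage points or less lies between them (winter / spring / neither)
2. final ring, as a percentage of the solid substrate charged, in winter
3. final ring, as a percentage of the solid substrate charged, in spring

Two chemists argue over these runs. The first looks at the loss of solid substrate. The north-west run at 15 °C loses it steadily, at a reading of 0.122 M min⁻¹ per starting volume. Early on, north-west reads 0.0941 M min⁻¹. North-east, at 37 °C with 1.6 M of solid, reads 0.0768 M min⁻¹. Heat and more solid together show no gain there, so the first takes going into solution as the rate-limiting step of the loss, at a fixed pace. For 0.78 M that gives 6.38 min, the clearing time, which is the charge of solid substrate divided by the pace. Winter stops at 5.0 min, before clearing, so the first caps its ring at 78.4%. Spring runs 10 min, past clearing, so the first gives it the full charge as its cap.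

The second looks at ring. At 3.00 min, north-west has lost 90.9% but shows 59.3% ring. At 60.0 s, north-east has lost 4.80% and shows 5.9% ring. So the second holds that something waits on the way to ring, and that heat empties the wait. Spring stays at 5 °C, colder than north-west, so the second expects it below 65.2%, the share of the lost solid that north-west showed as ring at 3.00 min. The second prefers winter at 45 °C, with the cap of 78.4%.

The forecast sides with the first: 72% for winter, 83% for spring, and spring higher. Its words are “Spring should end higher, mainly because it runs longer.”

The simulation gives 57.9% in winter and 81.5% in spring, so spring ends higher and the first view wins.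

    starting material + activator → activated form (k = 0.0658 L mol⁻¹ s⁻¹, Ea = 44.0 kJ mol⁻¹)
    activated form → ring (k = 0.00667 s⁻¹, Ea = 88.0 kJ mol⁻¹)
    starting material + activated form → open dimer (k = 0.00712 L mol⁻¹ s⁻¹, Ea = 56.0 kJ mol⁻¹)
    solid substrate ⇌ starting material, rate k4*(cs4 - [starting material]) while solid is left; crystals form when [starting material] > cs4 (solubility = 0.300 M, k = 0.00474 s⁻¹)
    activator + ring → over-reaction product (k = 8.17 × 10⁻⁵ L mol⁻¹ s⁻¹, Ea = 63.0 kJ mol⁻¹)
    starting material ⇌ dormant form (K = 1.40, k = 0.00361 s⁻¹, Ea = 69.0 kJ mol⁻¹, ΔH = 25.0 kJ mol⁻¹)
    (constants at 5 °C)

Winter ends with 22.1% solid substrate, and the clearing time reckoned 21.6%. Spring's time beyond the reckoned clearing is 3.62 min, about twice the 1.7 min half-life of activated form going to ring, and spring ends with 10.9% activated form beside 81.5% ring.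

The second view has its region in a repeat of spring at 20 °C. Reckoned as before, the clearing time is 6.38 min against 10 min, so the cap is the full charge and the second's heat has time to work on the wait. That flask ends with 0% solid substrate and 90.6% ring, 9.1 percentage points more than spring.

The data come from a simulation on assumed constants, and the scatter is random.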